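The readings are simulated from invented constants; noise was put on by code.

1. In the dawn run starting material, open intermediate and target added up to 101% of the charge at 2.00 min, against a scatter of 2 percentage points, so I took the loss of starting material as the opening step and followed its rate.

| flask | starting material | partner | temperature | remark | time |
|---|---|---|---|---|---|
| spring | 0.75 M | 1.5 equiv | 5 °C | run made earlier |  |
| dawn | 0.75 M | 1.5 equiv | 40 °C | run made earlier |  |
| alder | 1.5 M | 1.50 equiv | 70 °C |  | 4.0 min |
| oak | 1.5 M | 1.50 equiv | 40 °C |  | 4.0 min |
| cedar | 1.5 M | 1.50 equiv | 10 °C |  | 4.0 min |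

| run | time / min | open intermediate / % | target / % | starting material / % |
|---|---|---|---|---|
| spring | 8.00 | 3 | 0 | 98 |
| spring | 12.0 | 5 | 2 | 96 |
| spring | 20.0 | 9 | 0 | 91 |
| spring | 30.0 | 10 | 1 | 88 |
| spring | 60.0 | 22 | 4 | 77 |
| spring | 90.0 | 37 | 0 | 62 |
| dawn | 1.33 | 28 | 4 | 71 |
| dawn | 2.00 | 37 | 2 | 62 |
| dawn | 4.00 | 57 | 9 | 39 |
| dawn | 6.00 | 67 | 9 | 22 |
| dawn | 12.0 | 73 | 16 | 3 |
| dawn | 20.0 | 67 | 21 | 0 |

(scatter of a reading: 2 percentage points)

- the numbers in the tables scatter by 2 percentage points (one standard deviation)

1. the flask that comes out highest in amount of open intermediate, in percent of the starting material charged, or "all alike" when all lie within 1.5 percentage points (alder / oak / cedar / all alike)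
2. open intermediate at the end, in percent of the starting material charged, alder
3. open intermediate at the end, in percent of the starting material charged, oak
4. open intermediate at the end, in percent of the starting material charged, cedar

2. I read a first-order opening constant, the logarithm of charge over what is left, divided by the time. The dawn run gave 0.252 min⁻¹ at 40 °C, and the spring run gave 0.00531 min⁻¹ at 5 °C, so the activation energy was 79.9 kJ mol⁻¹. Both runs stood at 0.75 M, so carrying the constant to 1.5 M was my assumption.

3. For oak I took the opening rate to start at 0.252 min⁻¹ of the charge, which over 4.0 min would have counted 1.01 charges unslowed. Taking the rate to follow the starting material left, I reckoned it to end at a factor 0.365 of its start. Averaged over the run that gave 0.630, the mean slowing factor: the average rate over the run divided by the starting rate.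

4. I therefore reckoned oak to open 63.6%. Taking off 6.67%, the mean target of the three dawn readings around that time, I expected 56.9% open intermediate.

5. For cedar my reckoned constant became 0.00978 min⁻¹, the factor 0.981, and the opened share 3.83%, less than my figure for oak. For alder my reckoned constant became 3.69 min⁻¹ and the factor 0.0678, but I could not read a temperature law for the onward loss from the two runs, so I committed to no alder number.

6. The forecast said 27% for alder, 55% for oak and 3.4% for cedar, with “Oak most likely comes out highest”.

7. Oak came out highest at 57.2%, with cedar at 3.57% and alder at 0.00686%; alder had held 15.9% open intermediate at 2.00 min.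

    starting material → open intermediate (k = 0.0670 s⁻¹, Ea = 82.0 kJ mol⁻¹)
    partner → second intermediate (k = 0.00760 s⁻¹, Ea = 107 kJ mol⁻¹)
    open intermediate + second intermediate → target (k = 0.530 L mol⁻¹ s⁻¹, Ea = 50.0 kJ mol⁻¹)
    target ⇌ isomer of the product (K = 1.20, k = 0.0200 s⁻¹, Ea = 91.0 kJ mol⁻¹, ΔH = −5.00 kJ mol⁻¹)
    second intermediate → side product (k = 0.00950 s⁻¹, Ea = 103 kJ mol⁻¹)
    (constants at 70 °C)

8. In oak, the factor gave 63.6% opened, and the conversion was 64.1%. For cedar read at 15 min, the factor became 0.930 and the opened share 13.6%, and that flask held 12.6% open intermediate.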